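The numbers are those of an exercise; what happens was integrated by code.

Set the flasks side by side and ask what the charge can change.

| flask | substrate | time |
|---|---|---|
| summer | 0.030 M | 30 s |
| autumn | 0.050 M | 30 s |
| midnight | 0.080 M | 30 s |

    substrate ⇌ dormant form (K1 = 2.32, k1 = 0.0546 /s)
    substrate ⇌ target + by-product (K2 = 0.039 M, k2 = 0.0325 /s)
    target → over-reaction product (k3 = 0.00534 /s)

- "hardly changes" means that all values lie within two and a half points (for a concentration: within two and a half percent of the largest)
- run time (summer): 30 s

* amount of target at the end, in percent of the substrate charged for summer, autumn, midnight, in this order
* how that number moves from the first to the last of them (hardly changes / falls, then rises / falls all the way / rises all the way / rises, then falls)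

In the summer flask, substrate and dormant form relax towards their ratio with a half-life of 8.87 s, shorter than the run of 30 s, so I freeze that pair at its equilibrium, a pre-equilibrium. Target there has a half-life of 130 s by over-reaction alone, longer than the run, so I set that step aside.

Let x be the share of the charge c that has passed into target and by-product. Unconverted material divides by the frozen ratio, and the second step balances when target times by-product equals its constant times substrate:

x · x / (1 − x) = 0.039 M / ((1 + 2.32) · c)

The right side is 0.392 for summer, 0.235 for autumn and 0.147 for midnight, which gives

x = 46.0 %, 38.1 %, 31.7 %.

I call x the balance share: the part of the charge the second step can deliver before its way back cancels its way forward. At midnight it stands lower than in summer by 14 percentage points. But this number has no clock: in the summer flask, the forward half-life of substrate by the second step alone is 21 s, which is 0.711 of the run. So I commit to a falling row with each target share below its balance share, and I name no levels.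

The forecast gives 32 %, 30 % and 28 %, a row that falls all the way, on the ground that “The reverse step is second order, so it bites harder at higher concentration”.

The flasks give 32.2 %, 30.2 % and 27.8 %, a row that falls all the way. By-product counts every net passage through the second step, and the midnight flask holds 0.0249 M at 30.0 s, which is 31.1 % of its charge. Against its balance share of 31.7 %, that is 0.981 of the way. The summer flask holds 0.0108 M, which is 35.8 % of its charge against 46.0 %, or 0.778 of the way.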